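Target: an isoflavan-quinone. Ring A (6-OH, 7,8-di-OMe) is fused to pyran ring C (O1, C2, C3, C4), and the dimethoxyquinone ring B sits on C3 (S). The quinone is unmasked last from a tribenzyl isoflavan by hydrogenolysis and selective oxidation of the ring-B hydroquinone.
Enabling feature: C4 is a benzylic CH2 ortho to O1 on the electron-rich ring A, so O1/ring A/C4 is a masked o-quinone methide. C3 and C2 are the α-carbon and the carboxyl carbon of a ring-B arylacetic acid.
Key disconnection: C3–C4 and O1–C2 of a 3-aryl-dihydrocoumarin lead back to the ring-B arylacetic acid and a ring-A 2-(tosylmethyl)phenol. A chiral isothiourea-bound enolate joins them in a formal [4+2] that sets C3.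
C2 is then lowered from carboxyl to CH2 by full reduction to the phenol-alcohol and Mitsunobu re-closure of O1–C2. This avoids a lactol that would equilibrate with an epimerisable α-aryl aldehyde.
Both arenes come from 2,3-dimethoxy-1,4-benzoquinone. Rings A and B are bought as that carbocycle, and ring C is the only ring built (closed in step 10, re-closed at the ether level in step 12).
Key step: step 10

Assumption: the sense of induction follows the accepted model for isothiourea-bound (Z)-enolates (enolate O syn to S, attack anti to the pseudoaxial C2-phenyl), which assigns 3S to (2R,3S)-HyperBTM; both catalyst antipodes are commercial, so the other one is used if a first run shows the opposite sense.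

Step 1
Reactants: 1 2,3-dimethoxy-1,4-benzoquinone
Product: 2 2,3-dimethoxybenzene-1,4-diol
Conditions: Na2S2O4, EtOAc/H2O, rt
Reagents that add atoms: none
Why: Dithionite reduction of a p-quinone to its hydroquinone is fast in a two-phase system and touches nothing else in the molecule.

Step 2
Reactants: 2 2,3-dimethoxybenzene-1,4-diol; 3 benzyl bromide
Product: 4 4-(benzyloxy)-2,3-dimethoxyphenol
Conditions: BnBr (1.0 equiv), K2CO3, DMF, Ar, rt
Reagents that add atoms: benzyl bromide (3), BrCc1ccccc1
Why: Williamson etherification of a symmetric hydroquinone with two equivalent hydroxyls can give only one mono-ether, which is separated through its solubility in aqueous NaOH, while the bis-ether formed alongside is the product of step 6 and is added to that batch.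

Step 3
Reactants: 4 4-(benzyloxy)-2,3-dimethoxyphenol; 5 formaldehyde (as paraformaldehyde)
Product: 6 5-(benzyloxy)-2-hydroxy-3,4-dimethoxybenzaldehyde
Conditions: MgCl2, Et3N, (CH2O)n, MeCN, reflux; aq HCl work-up
Reagents that add atoms: formaldehyde (5, as paraformaldehyde), C=O
Why: In the Casnati–Skattebøl ortho-formylation the magnesium phenoxide delivers formaldehyde to the only free carbon ortho to the OH, which rules out attack at the electronically similar carbon next to OBn, and a second formaldehyde oxidises the bound benzylic alkoxide by hydride transfer.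

Step 4
Reactants: 6 5-(benzyloxy)-2-hydroxy-3,4-dimethoxybenzaldehyde
Product: 7 4-(benzyloxy)-6-(hydroxymethyl)-2,3-dimethoxyphenol
Conditions: NaBH4, THF/MeOH, 0 °C
Reagents that add atoms: none
Why: Borohydride reduction of the aldehyde gives the salicyl alcohol and leaves the aryl ethers untouched.

Step 5
Reactants: 7 4-(benzyloxy)-6-(hydroxymethyl)-2,3-dimethoxyphenol; 8 sodium p-toluenesulfinate
Product: 9 4-(benzyloxy)-2,3-dimethoxy-6-(tosylmethyl)phenol
Conditions: p-TolSO2Na (1.5 equiv), HCO2H/H2O, rt to 40 °C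
Reagents that add atoms: sodium p-toluenesulfinate (8), Cc1ccc(cc1)S(=O)[O-].[Na+]
Why: In this SN1-type sulfinate alkylation, acid-promoted loss of water (helped by the ortho-OH and the para-methoxy group) gives a benzylic cation/o-quinone methide that the soft sulfur of the sulfinate traps, the sulfone being the thermodynamic product of this reversible capture.

Step 6
Reactants: 2 2,3-dimethoxybenzene-1,4-diol; 3 benzyl bromide
Product: 10 1,4-bis(benzyloxy)-2,3-dimethoxybenzene
Conditions: BnBr (2.5 equiv), K2CO3, DMF, Ar, 60 °C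
Reagents that add atoms: benzyl bromide (3), BrCc1ccccc1
Why: Exhaustive Williamson etherification installs benzyl groups, chosen so that all O-benzyl groups of the coupled product fall in a single hydrogenolysis.

Step 7
Reactants: 10 1,4-bis(benzyloxy)-2,3-dimethoxybenzene
Product: 11 1,4-bis(benzyloxy)-5-bromo-2,3-dimethoxybenzene
Conditions: NBS (1.0 equiv), MeCN, 0 °C, dark
Reagents that add atoms: N-bromosuccinimide, O=C1CCC(=O)N1Br
Why: Electrophilic aromatic bromination of the tetra-alkoxyarene gives one monobromide because the two free ring carbons are symmetry-equivalent, and polar solvent in the dark suppresses radical benzylic bromination.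

Step 8
Reactants: 11 1,4-bis(benzyloxy)-5-bromo-2,3-dimethoxybenzene; 12 diethyl malonate
Product: 13 diethyl 2-[2,5-bis(benzyloxy)-3,4-dimethoxyphenyl]malonate
Conditions: Pd2(dba)3 (2 mol %), P(t-Bu)3·HBF4 (8 mol %), K3PO4, toluene, 80 °C
Reagents that add atoms: diethyl malonate (12), CCOC(=O)CC(=O)OCC
Why: Palladium-catalysed α-arylation of a malonate (Buchwald–Hartwig type) with a bulky electron-rich phosphine accepts electron-rich, ortho-alkoxy aryl bromides and stops at monoarylation.

Step 9
Reactants: 13 diethyl 2-[2,5-bis(benzyloxy)-3,4-dimethoxyphenyl]malonate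
Product: 15 [2,5-bis(benzyloxy)-3,4-dimethoxyphenyl]acetic acid, via arylmalonic acid 14 (not isolated)
Conditions: KOH, EtOH/H2O, reflux; aq HCl, 0 °C; then toluene, 110 °C
Reagents that add atoms: potassium hydroxide, [K+].[OH-]
Why: Saponification followed by thermal decarboxylation of the arylmalonic acid (malonic ester synthesis) proceeds under conditions that aryl benzyl and methyl ethers tolerate.

Step 10
Reactants: 15 [2,5-bis(benzyloxy)-3,4-dimethoxyphenyl]acetic acid (1.3 equiv); 9 4-(benzyloxy)-2,3-dimethoxy-6-(tosylmethyl)phenol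
Product: 19 (3S)-6-(benzyloxy)-3-[2,5-bis(benzyloxy)-3,4-dimethoxyphenyl]-7,8-dimethoxychroman-2-one, via pivalic mixed anhydride 16 (not isolated), via ammonium enolate 17 (not isolated), via ortho-quinone methide 18 (not isolated)
Conditions: t-BuCOCl, i-Pr2NEt, CH2Cl2, 0 °C; then (2R,3S)-HyperBTM (10 mol %), Cs2CO3, slow addition of 9, 0 °C; pH 6 buffer quench
Reagents that add atoms: none
Why: Anhydride 16 N-acylates the isothiourea and deprotonation gives the (Z)-C1-ammonium enolate 17, held flat by the 1,5-O···S contact, while carbonate deprotonates the phenol of 9 and sulfinate departs (E1cB, pushed by the C7 methoxy group para to the benzylic position) to give methide 18 in low stationary concentration. The enolate carbon (C3) adds to the exocyclic CH2 of 18 (C4) as ring A rearomatises, and the freed phenoxide O1 then attacks the acyl-ammonium carbonyl C2 in a 6-exo-trig lactonisation that closes ring C and turns the catalyst over. This is the known chiral Lewis-base (isothiourea or N-heterocyclic carbene) enolate formal [4+2] annulation of in situ generated o-quinone methides to 3-substituted dihydrocoumarins. C3 is the only stereocentre because the methide terminus carries two hydrogens, and it is set by the pseudoaxial C2-phenyl group of the catalyst, which shields one enolate face so that the (2R,3S) catalyst should give 3S. The step needs C–C bond formation to outrun O-acylation of the phenoxide and oligomerisation of 18, which rapid sulfinate loss, slow addition of 9, reversible re-addition of sulfinate as a reservoir and an excess of 15 should secure, and regiochemistry is fixed because 18 has a single electrophilic carbon. Erosion at the acidic C3–H is limited by the low temperature, the electron-rich ortho-substituted ring B, the buffered quench and immediate use in step 11.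

Step 11
Reactants: 19 (3S)-6-(benzyloxy)-3-[2,5-bis(benzyloxy)-3,4-dimethoxyphenyl]-7,8-dimethoxychroman-2-one
Product: 20 4-(benzyloxy)-6-{(2S)-2-[2,5-bis(benzyloxy)-3,4-dimethoxyphenyl]-3-hydroxypropyl}-2,3-dimethoxyphenol
Conditions: LiBH4, THF, 0 °C; aq NH4Cl
Reagents that add atoms: none
Why: Lithium borohydride reduction of the activated aryl ester is fast and only weakly basic, the transient α-aryl aldehyde is reduced faster than it can enolise, and going straight to the diol avoids a lactol in equilibrium with that aldehyde, so C3 should stay S.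

Step 12
Reactants: 20 4-(benzyloxy)-6-{(2S)-2-[2,5-bis(benzyloxy)-3,4-dimethoxyphenyl]-3-hydroxypropyl}-2,3-dimethoxyphenol
Product: 21 (3S)-6-(benzyloxy)-3-[2,5-bis(benzyloxy)-3,4-dimethoxyphenyl]-7,8-dimethoxychroman
Conditions: PPh3, DIAD, THF, 0 °C to rt
Reagents that add atoms: none
Why: The intramolecular Mitsunobu etherification (6-exo-tet), the standard isoflavan ring closure, joins the only free phenol O1 to the activated primary carbon C2 and makes or breaks no bond at C3.

Step 13
Reactants: 21 (3S)-6-(benzyloxy)-3-[2,5-bis(benzyloxy)-3,4-dimethoxyphenyl]-7,8-dimethoxychroman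
Product: 22 2-[(3S)-6-hydroxy-7,8-dimethoxychroman-3-yl]-5,6-dimethoxybenzene-1,4-diol
Conditions: H2 (1 atm), 10% Pd/C, EtOAc/EtOH, rt; filtered under Ar and used directly
Reagents that add atoms: none
Why: Catalytic hydrogenolysis cleaves the three O-benzyl bonds, whereas the chroman O1–C2 bond is not benzylic and the methyl ethers and C3 are inert.

Step 14
Reactants: 22 2-[(3S)-6-hydroxy-7,8-dimethoxychroman-3-yl]-5,6-dimethoxybenzene-1,4-diol
Product: 23 5-[(3S)-6-hydroxy-7,8-dimethoxychroman-3-yl]-2,3-dimethoxycyclohexa-2,5-diene-1,4-dione (target)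
Conditions: Ag2O (1.1 equiv), Na2SO4, EtOAc, rt
Reagents that add atoms: none
Why: In this silver(I) oxide oxidation of a hydroquinone to a p-quinone, the ubiquinol-type ring B is a two-electron donor at much lower potential than the lone ring-A phenol, and with about one equivalent of oxidant any ring-A phenoxyl would be reduced back by remaining hydroquinone, so only ring B should be oxidised.

Compound list
1 | 2,3-dimethoxy-1,4-benzoquinone | COC1=C(OC)C(=O)C=CC1=O | starting material
2 | 2,3-dimethoxybenzene-1,4-diol | COc1c(O)ccc(O)c1OC | intermediate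
3 | benzyl bromide | BrCc1ccccc1 | starting material
4 | 4-(benzyloxy)-2,3-dimethoxyphenol | COc1c(O)ccc(OCc2ccccc2)c1OC | intermediate
5 | formaldehyde (as paraformaldehyde) | C=O | starting material
6 | 5-(benzyloxy)-2-hydroxy-3,4-dimethoxybenzaldehyde | COc1c(O)c(C=O)cc(OCc2ccccc2)c1OC | intermediate
7 | 4-(benzyloxy)-6-(hydroxymethyl)-2,3-dimethoxyphenol | COc1c(O)c(CO)cc(OCc2ccccc2)c1OC | intermediate
8 | sodium p-toluenesulfinate | Cc1ccc(cc1)S(=O)[O-].[Na+] | starting material
9 | 4-(benzyloxy)-2,3-dimethoxy-6-(tosylmethyl)phenol | Cc1ccc(cc1)S(=O)(=O)Cc1cc(OCc2ccccc2)c(OC)c(OC)c1O | intermediate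
10 | 1,4-bis(benzyloxy)-2,3-dimethoxybenzene | COc1c(OCc2ccccc2)ccc(OCc2ccccc2)c1OC | intermediate
11 | 1,4-bis(benzyloxy)-5-bromo-2,3-dimethoxybenzene | COc1c(OC)c(OCc2ccccc2)c(Br)cc1OCc1ccccc1 | intermediate
12 | diethyl malonate | CCOC(=O)CC(=O)OCC | starting material
13 | diethyl 2-[2,5-bis(benzyloxy)-3,4-dimethoxyphenyl]malonate | CCOC(=O)C(C(=O)OCC)c1cc(OCc2ccccc2)c(OC)c(OC)c1OCc1ccccc1 | intermediate
14 | 2-[2,5-bis(benzyloxy)-3,4-dimethoxyphenyl]malonic acid | OC(=O)C(C(O)=O)c1cc(OCc2ccccc2)c(OC)c(OC)c1OCc1ccccc1 | intermediate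
15 | [2,5-bis(benzyloxy)-3,4-dimethoxyphenyl]acetic acid | OC(=O)Cc1cc(OCc2ccccc2)c(OC)c(OC)c1OCc1ccccc1 | intermediate
16 | [2,5-bis(benzyloxy)-3,4-dimethoxyphenyl]acetic pivalic anhydride | CC(C)(C)C(=O)OC(=O)Cc1cc(OCc2ccccc2)c(OC)c(OC)c1OCc1ccccc1 | intermediate
17 | (Z)-2-[2,5-bis(benzyloxy)-3,4-dimethoxyphenyl]-1-[(2R,3S)-3-isopropyl-2-phenyl-3,4-dihydro-2H-benzo[4,5]thiazolo[3,2-a]pyrimidin-1-ium-1-yl]ethen-1-olate (C1-ammonium enolate) | [O-]/C(=C\c1cc(OCc2ccccc2)c(OC)c(OC)c1OCc1ccccc1)[N+]1=C2Sc3ccccc3N2C[C@H](C(C)C)[C@@H]1c1ccccc1 | intermediate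
18 | 4-(benzyloxy)-2,3-dimethoxy-6-methylidenecyclohexa-2,4-dien-1-one (o-quinone methide) | C=C1C=C(OCc2ccccc2)C(OC)=C(OC)C1=O | intermediate
19 | (3S)-6-(benzyloxy)-3-[2,5-bis(benzyloxy)-3,4-dimethoxyphenyl]-7,8-dimethoxychroman-2-one | COc1c(OC)c(OCc2ccccc2)cc([C@H]2C(=O)Oc3c(cc(OCc4ccccc4)c(OC)c3OC)C2)c1OCc1ccccc1 | intermediate
20 | 4-(benzyloxy)-6-{(2S)-2-[2,5-bis(benzyloxy)-3,4-dimethoxyphenyl]-3-hydroxypropyl}-2,3-dimethoxyphenol | COc1c(OC)c(OCc2ccccc2)cc([C@@H](CO)Cc2cc(OCc3ccccc3)c(OC)c(OC)c2O)c1OCc1ccccc1 | intermediate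
21 | (3S)-6-(benzyloxy)-3-[2,5-bis(benzyloxy)-3,4-dimethoxyphenyl]-7,8-dimethoxychroman | COc1c(OC)c(OCc2ccccc2)cc([C@H]2COc3c(cc(OCc4ccccc4)c(OC)c3OC)C2)c1OCc1ccccc1 | intermediate
22 | 2-[(3S)-6-hydroxy-7,8-dimethoxychroman-3-yl]-5,6-dimethoxybenzene-1,4-diol | COc1c(OC)c(O)cc([C@H]2COc3c(cc(O)c(OC)c3OC)C2)c1O | intermediate
23 | 5-[(3S)-6-hydroxy-7,8-dimethoxychroman-3-yl]-2,3-dimethoxycyclohexa-2,5-diene-1,4-dione | COC1=C(OC)C(=O)C([C@H]2COc3c(cc(O)c(OC)c3OC)C2)=CC1=O | target

Total step count: 14.
Longest linear sequence: 10 steps (1, 2, 3, 4, 5, 10, 11, 12, 13, 14). The ring-B branch (1, 6, 7, 8, 9, then 10–14) has the same length.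

Steps most likely to fail

**Step 10.**
- What may go wrong: the ortho-benzyloxy group may twist ring B out of the enolate plane, so one face is shielded incompletely.
- The product may lose configuration at C3 through base-induced enolisation of the aryl ester.
- The phenoxide of 9 may be acylated on oxygen, or the methide may condense with itself.

Fallback: auxiliary-controlled Evans alkylation, setting out from 6 and 15 and coming back at 20. Aldehyde 6 is O-allylated (allyl bromide, K2CO3, DMF) to 2-(allyloxy)-5-(benzyloxy)-3,4-dimethoxybenzaldehyde F1. F1 is reduced (NaBH4, MeOH) to [2-(allyloxy)-5-(benzyloxy)-3,4-dimethoxyphenyl]methanol F2. An Appel reaction (CBr4, PPh3, CH2Cl2, 0 °C) converts F2 into 2-(allyloxy)-5-(benzyloxy)-1-(bromomethyl)-3,4-dimethoxybenzene F3, which is used crude. Acid 15 is activated as anhydride 16 and coupled with lithiated (S)-4-benzyloxazolidin-2-one to give (4S)-4-benzyl-3-{[2,5-bis(benzyloxy)-3,4-dimethoxyphenyl]acetyl}-1,3-oxazolidin-2-one F4. Its chelated (Z)-sodium enolate (NaHMDS, THF, −78 °C) is alkylated by F3 on the face away from the auxiliary benzyl group. This gives (4S)-3-{(2S)-3-[2-(allyloxy)-5-(benzyloxy)-3,4-dimethoxyphenyl]-2-[2,5-bis(benzyloxy)-3,4-dimethoxyphenyl]propanoyl}-4-benzyl-1,3-oxazolidin-2-one F5. LiBH4 (THF, H2O, 0 °C) removes the auxiliary to give (2S)-3-[2-(allyloxy)-5-(benzyloxy)-3,4-dimethoxyphenyl]-2-[2,5-bis(benzyloxy)-3,4-dimethoxyphenyl]propan-1-ol F6. Tsuji–Trost deallylation (Pd(PPh3)4, morpholine, THF) then frees the phenol and delivers 20.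

**Step 11.**
- What may go wrong: C3 may be partly scrambled by enolisation of the lactone, or of the transient aldehyde, by boron alkoxide and phenoxide species before hydride transfer is complete.
- The reduction may stall at the lactol stage.

Fallback: ring-retaining reductive acetylation and ionic reduction, setting out from 19 and coming back at 21, so that 20 and step 12 are bypassed. DIBAL-H (1.1 equiv, CH2Cl2, −78 °C) is followed in the same flask by Ac2O, pyridine and DMAP at −78 °C. This traps the aluminium hemiacetal in its cyclic form, with no free lactol or open aldehyde, as (3S)-6-(benzyloxy)-3-[2,5-bis(benzyloxy)-3,4-dimethoxyphenyl]-7,8-dimethoxychroman-2-yl acetate (C2 epimers) F7. Et3SiH (excess) and BF3·OEt2 in CH2Cl2 at −78 °C reduce the derived oxocarbenium ion to 21.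

**Step 5.**
- What may go wrong: acid ionisation of the very electron-rich salicyl alcohol may lead to Friedel–Crafts self-condensation and oligomerisation faster than sulfinate capture.

Fallback: an amine leaving group under non-acidic conditions, setting out from 4 and coming back at 9, so that steps 3–5 are bypassed. A Mannich reaction of 4 (aq Me2NH, aq CH2O, EtOH, rt to reflux) attacks the only free position ortho to the OH and gives 4-(benzyloxy)-6-[(dimethylamino)methyl]-2,3-dimethoxyphenol F8. Methyl iodide (Et2O/MeCN) gives [5-(benzyloxy)-2-hydroxy-3,4-dimethoxybenzyl]trimethylammonium iodide F9. Warming F9 with sodium p-toluenesulfinate 8 (EtOH/H2O, 70 °C) expels the amine, and the sulfinate adds to the methide to give 9.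

Further compounds
F1 | step 10 | 2-(allyloxy)-5-(benzyloxy)-3,4-dimethoxybenzaldehyde | C=CCOc1c(C=O)cc(OCc2ccccc2)c(OC)c1OC
F2 | step 10 | [2-(allyloxy)-5-(benzyloxy)-3,4-dimethoxyphenyl]methanol | C=CCOc1c(CO)cc(OCc2ccccc2)c(OC)c1OC
F3 | step 10 | 2-(allyloxy)-5-(benzyloxy)-1-(bromomethyl)-3,4-dimethoxybenzene | C=CCOc1c(CBr)cc(OCc2ccccc2)c(OC)c1OC
F4 | step 10 | (4S)-4-benzyl-3-{[2,5-bis(benzyloxy)-3,4-dimethoxyphenyl]acetyl}-1,3-oxazolidin-2-one | O=C1OC[C@H](Cc2ccccc2)N1C(=O)Cc1cc(OCc2ccccc2)c(OC)c(OC)c1OCc1ccccc1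
F5 | step 10 | (4S)-3-{(2S)-3-[2-(allyloxy)-5-(benzyloxy)-3,4-dimethoxyphenyl]-2-[2,5-bis(benzyloxy)-3,4-dimethoxyphenyl]propanoyl}-4-benzyl-1,3-oxazolidin-2-one | O=C1OC[C@H](Cc2ccccc2)N1C(=O)[C@@H](Cc1cc(OCc2ccccc2)c(OC)c(OC)c1OCC=C)c1cc(OCc2ccccc2)c(OC)c(OC)c1OCc1ccccc1
F6 | step 10 | (2S)-3-[2-(allyloxy)-5-(benzyloxy)-3,4-dimethoxyphenyl]-2-[2,5-bis(benzyloxy)-3,4-dimethoxyphenyl]propan-1-ol | OC[C@@H](Cc1cc(OCc2ccccc2)c(OC)c(OC)c1OCC=C)c1cc(OCc2ccccc2)c(OC)c(OC)c1OCc1ccccc1
F7 | step 11 | (3S)-6-(benzyloxy)-3-[2,5-bis(benzyloxy)-3,4-dimethoxyphenyl]-7,8-dimethoxychroman-2-yl acetate (C2 epimers) | CC(=O)OC1Oc2c(C[C@H]1c1cc(OCc3ccccc3)c(OC)c(OC)c1OCc1ccccc1)cc(OCc1ccccc1)c(OC)c2OC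
F8 | step 5 | 4-(benzyloxy)-6-[(dimethylamino)methyl]-2,3-dimethoxyphenol | CN(C)Cc1cc(OCc2ccccc2)c(OC)c(OC)c1O
F9 | step 5 | [5-(benzyloxy)-2-hydroxy-3,4-dimethoxybenzyl]trimethylammonium iodide | C[N+](C)(C)Cc1cc(OCc2ccccc2)c(OC)c(OC)c1O.[I-]
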